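**Retrosynthetic overview**

1. Last step: selective acetylation of the secondary C14–OH of the 14,15-diol beside the tertiary C15–OH.
2. Key disconnection C12–C13: the neopentyl alcohol carrying the whole bicyclic core (C1–C12) is joined to racemic 2-methylbutane-2,3-diol (C13–C15) in one redox-neutral, enantioselective hydrogen-borrowing (Guerbet-type) coupling that also sets C14.
3. The neopentyl alcohol comes from the bare skeleton by cytochrome P450 hydroxylation of the pro-R methyl on C11 (late C–H oxidation; sets C11).
4. Rings: the cyclobutane (C1–C9–C10–C11) and the nine-membered ring (C1 to C9) are bought, with C1 and C9, as (−)-β-caryophyllene. The oxirane (C4–O–C5) is the only ring formed, by syn-dihydroxylation of the E-C4=C5 bond and closure with inversion at C5.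
5. Enabling feature: C12 sits on the quaternary cyclobutane carbon C11, so the C12 aldehyde has no α-hydrogen; C15 carries two methyls and OH, so the C13–C15 ketone enolises only at C13. The crossed aldol inside the hydrogen-borrowing cycle therefore has one possible course, and C11 cannot epimerise.

Key step: step 4

Numbering remark: C1–C11 are the bicyclo[7.2.0]undecane atoms (C1/C9 ring fusion, C4/C5 oxirane carbons, C8 bears the exocyclic methylene, C10 cyclobutane CH2, C11 quaternary); C12–C15 is the chain on C11. The same numbers are used for all intermediates, so before hydroxylation "C12" is the C11 methyl cis to H-1.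

Assumption: a P450 variant that hydroxylates the pro-R C11 methyl of the cis-oxide with useful selectivity is found by panel screening; this selectivity is a property of the enzyme and cannot be predicted from the substrate alone.

**Route**

Step 1
Reactants: 1 (−)-β-caryophyllene [(1R,9S), E-C4=C5]
Product: 2 (1R,4R,5R,9S)-4,11,11-trimethyl-8-methylenebicyclo[7.2.0]undecane-4,5-diol (syn-diol)
Conditions: OsO4 (2 mol%), NMO (1.05 equiv), acetone/H2O 8:1, 0 °C
Reagents that add atoms: N-methylmorpholine N-oxide C[N+]1([O-])CCOCC1; water O; osmium tetroxide O=[Os](=O)(=O)=O (catalytic oxygen carrier)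
Why: Catalytic OsO4/NMO syn-dihydroxylation ([3+2] osmate ester, then hydrolysis): the strained, trisubstituted E-C4=C5 bond should react much faster than the 1,1-disubstituted exocyclic alkene, and the reagent can reach it only from the outer face of the E-cyclononene, the face from which peracids give the natural (4R,5R)-oxide, so both C–O bonds form syn and C4 and C5 are set as 4R,5R.

Step 2
Reactants: 2 (1R,4R,5R,9S)-syn-4,5-diol
Product: 4 (1R,4R,5S,9S)-4,5-epoxy-4,11,11-trimethyl-8-methylenebicyclo[7.2.0]undecane (cis-fused oxirane), via C5 mesylate 3 (not isolated)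
Conditions: MsCl (1.1 equiv), Et3N, CH2Cl2, −10 °C; then K2CO3, MeOH, 0 °C to rt
Reagents that add atoms: none
Why: Selective sulfonylation of the secondary C5–OH (the C4–OH is tertiary) followed by intramolecular Williamson etherification (3-exo-tet), in which the C4 alkoxide displaces the C5 mesylate from the rear side, so C4 keeps its configuration and C5 is inverted to S, turning the syn-diol of the E-alkene into the cis-fused oxirane.

Step 3
Reactants: 4 (1R,4R,5S,9S)-cis-oxide
Product: 5 [(1R,4R,5S,9S,11R)-4,5-epoxy-4,11-dimethyl-8-methylenebicyclo[7.2.0]undecan-11-yl]methanol (C12 alcohol; CH2OH cis to H-1)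
Conditions: cytochrome P450 monooxygenase (P450-BM3 variant from a screening panel, E. coli whole cells), NADP+ (cat.), glucose dehydrogenase, D-glucose, air, KPi buffer pH 8.0, 2% DMSO, 25 °C
Reagents that add atoms: dioxygen O=O
Why: Cytochrome P450 monooxygenase C–H hydroxylation (hydrogen abstraction by the ferryl oxidant, then oxygen rebound), a biotransformation type documented for the C11 methyl groups of caryophyllene 4,5-oxides: the binding pocket and not the C–H bond strength decides the site, and the selected variant presents the pro-R methyl (cis to H-1) to the haem, which makes C11 an R-configured stereocentre while oxirane and alkene are left untouched.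

Step 4
Reactants: 5 C12 alcohol; 6 rac-2-methylbutane-2,3-diol (2 equiv)
Product: 11 (3R)-2-methyl-5-[(1R,4R,5S,9S,11R)-4,5-epoxy-4,11-dimethyl-8-methylenebicyclo[7.2.0]undecan-11-yl]pentane-2,3-diol (the 14R-configured 14,15-diol), via C12 aldehyde 7 (not isolated), via 3-hydroxy-3-methylbutan-2-one 8 (not isolated), via E-enone 9 (not isolated), via saturated ketone 10 (not isolated)
Conditions: RuCl2[(R)-tolbinap](pica) (2 mol%), t-BuOK (0.3 equiv), toluene, 40 °C, closed vessel under Ar
Reagents that add atoms: none
Why: Proposed new method: an enantioselective Guerbet-type hydrogen-borrowing cross-coupling in which the Ru(II) diphosphine/amine catalyst reversibly dehydrogenates 5 to aldehyde 7 and 6 to ketone 8, t-BuOK mediates their crossed aldol condensation to E-enone 9 (this forms the C12–C13 bond), and the stored hydrogen is returned first to the conjugated C=C (giving 10) and then, enantioface-selectively, to the C14 carbonyl (giving 11), with water as the only by-product. The closest known reaction type is the enantioselective Guerbet reaction of racemic aryl methyl carbinols with primary alcohols under Ru(II) diphosphine/diamine catalysis, together with the TolBINAP/PICA–Ru hydrogenation of tert-alkyl ketones; new here are the dialkyl α-hydroxy carbinol partner and the neopentyl alcohol. No ring is closed. The one new stereocentre, C14, is set by the catalyst, whose chiral diphosphine tells the C(CH3)2OH branch from the CH2CH2 chain in the outer-sphere hydride transfer (the (R)-ligand is chosen by analogy with tert-alkyl methyl ketones and the sense would be checked on 11), while the stereocentre of 6 is erased at the ketone stage, so racemic 6 suffices. The selectivity needed is cross- over self-condensation, and the substrate secures it: C11 is quaternary, so 7 has no α-hydrogen (no self-aldol, no epimerisation), and C15 is fully substituted, so 8 enolises only at C13. The outer-sphere Ru hydride reduces only polarised C=O and conjugated C=C bonds, so the exocyclic alkene and the trisubstituted oxirane, which should also tolerate sub-stoichiometric t-BuOK at 40 °C, are expected to survive.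

Step 5
Reactants: 11 (14R)-14,15-diol
Product: 12 target, (1R,4R,5S,9S,11R,14R)-14-acetoxy-4,5-epoxy core with free C15–OH (CNP0157071.2)
Conditions: Ac2O (1.5 equiv), pyridine, DMAP (5 mol%), CH2Cl2, 0 °C
Reagents that add atoms: acetic anhydride CC(=O)OC(C)=O
Why: DMAP-catalysed acyl transfer: at 0 °C only the secondary C14–OH is acetylated because the C15–OH is tertiary and shielded by its two methyl groups, and no stereocentre is touched.

**Compound list**

1 | (−)-β-caryophyllene, (1R,9S,4E) | C=C1CC/C=C(C)/CC[C@@H]2[C@@H]1CC2(C)C | starting material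
2 | (1R,4R,5R,9S)-syn-4,5-diol of the caryophyllene skeleton | C=C1CC[C@@H](O)[C@](C)(O)CC[C@@H]2[C@@H]1CC2(C)C | intermediate
3 | C5 mesylate of 2 (C4–OH free) | C=C1CC[C@@H](OS(C)(=O)=O)[C@](C)(O)CC[C@@H]2[C@@H]1CC2(C)C | intermediate
4 | (1R,4R,5S,9S)-cis-4,5-oxide, exocyclic C8 methylene | C=C1CC[C@@H]2O[C@]2(C)CC[C@@H]2[C@@H]1CC2(C)C | intermediate
5 | (11R)-C12 alcohol of 4 (CH2OH on C11, cis to H-1) | C=C1CC[C@@H]2O[C@]2(C)CC[C@@H]2[C@@H]1C[C@@]2(C)CO | intermediate
6 | rac-2-methylbutane-2,3-diol | CC(O)C(C)(C)O | starting material
7 | C12 aldehyde (CHO on C11, no α-hydrogen) | C=C1CC[C@@H]2O[C@]2(C)CC[C@@H]2[C@@H]1C[C@@]2(C)C=O | intermediate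
8 | 3-hydroxy-3-methylbutan-2-one | CC(=O)C(C)(C)O | intermediate
9 | E-enone, C12=C13, C14 ketone, C15 tertiary alcohol | C=C1CC[C@@H]2O[C@]2(C)CC[C@@H]2[C@@H]1C[C@@]2(C)/C=C/C(=O)C(C)(C)O | intermediate
10 | saturated C14 ketone with C15 tertiary alcohol | C=C1CC[C@@H]2O[C@]2(C)CC[C@@H]2[C@@H]1C[C@@]2(C)CCC(=O)C(C)(C)O | intermediate
11 | (14R)-14,15-diol | C=C1CC[C@@H]2O[C@]2(C)CC[C@@H]2[C@@H]1C[C@@]2(C)CC[C@@H](O)C(C)(C)O | intermediate
12 | target, (14R)-14-acetate with free C15–OH | C=C1CC[C@@H]2O[C@]2(C)CC[C@@H]2[C@@H]1C[C@@]2(C)CC[C@@H](OC(C)=O)C(C)(C)O | target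

**Step count and risks**

Total step count: 5. Longest linear sequence: 5 steps (1 → 2 → 4 → 5 → 11 → 12).

Steps most likely to fail:

1. Step 4 (bears the label). What may go wrong: the hydrogen-borrowing cycle stalls (loss of the aldehyde to Tishchenko-type esterification, slow aldol dehydration), the catalyst discriminates the two alkyl sides of the dialkyl ketone poorly, or the C14 configuration erodes through reversible dehydrogenation of the product. Fallback with known chemistry, setting out from 5 and coming back at 11:
   - Buffered Dess–Martin oxidation of 5 gives aldehyde 7, isolated this time.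
   - Horner–Wadsworth–Emmons olefination of 7 with the known reagent dimethyl [3-methyl-2-oxo-3-(triethylsilyloxy)butyl]phosphonate (LiCl, i-Pr2NEt, MeCN) forms the C12–C13 bond as the E-enone silyl ether F1.
   - Conjugate reduction with [(Ph3P)CuH]6 gives the saturated ketone silyl ether F2.
   - CBS reduction with the (S)-oxazaborolidine and catecholborane at low temperature (the silyloxy-bearing tertiary carbon as the large group) should give the (14R)-alcohol silyl ether F3.
   - TBAF removes the silyl group and gives 11.

2. Step 3. What may go wrong: oxidation at other sites (allylic C–H bonds, epoxidation of the exocyclic alkene), hydroxylation of the other diastereotopic methyl, or over-oxidation of the new alcohol. Fallback, setting out from 1 and coming back at 5; the hydroxylation is moved to the trans-oxide, the substrate for which microbial hydroxylation of the C11 methyls is documented, and the cis-oxirane is built afterwards: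
   - mCPBA on 1 gives (−)-caryophyllene oxide F4 (also an article of commerce).
   - Enzymatic hydroxylation gives the (11R)-hydroxymethyl trans-oxide F5.
   - TBSCl/imidazole gives the silyl ether F6.
   - Stereoretentive deoxygenation (WCl6/n-BuLi, THF) gives the E-alkene silyl ether F7.
   - The chemistry of steps 1 and 2 then gives the syn-diol silyl ether F8, its C5 mesylate F9 and the cis-oxide silyl ether F10.
   - TBAF gives 5.

3. Step 1. What may go wrong: osmylation from the other alkene face (leading into the 4S,5S series) or over-oxidation at the exocyclic alkene. Fallback, setting out from 1 and coming back at 4; the cis-oxirane is made by direct epoxidation of the Z-alkene instead: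
   - Thiyl-radical E→Z isomerisation of 1 (PhSSPh, hν) gives (−)-isocaryophyllene F11.
   - mCPBA (NaHCO3, CH2Cl2, 0 °C) should epoxidise its trisubstituted Z-alkene chemoselectively.
   - The face selectivity of this epoxidation is not assumed here: 4 would be separated from its (4S,5R)-isomer and assigned by NOE.

**Further compounds**

F1 | step 4 | E-enone triethylsilyl ether (silyl ether of 9) | C=C1CC[C@@H]2O[C@]2(C)CC[C@@H]2[C@@H]1C[C@@]2(C)/C=C/C(=O)C(C)(C)O[Si](CC)(CC)CC
F2 | step 4 | saturated ketone triethylsilyl ether (silyl ether of 10) | C=C1CC[C@@H]2O[C@]2(C)CC[C@@H]2[C@@H]1C[C@@]2(C)CCC(=O)C(C)(C)O[Si](CC)(CC)CC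
F3 | step 4 | (14R)-alcohol with C15 triethylsilyl ether | C=C1CC[C@@H]2O[C@]2(C)CC[C@@H]2[C@@H]1C[C@@]2(C)CC[C@@H](O)C(C)(C)O[Si](CC)(CC)CC
F4 | step 3 | (−)-caryophyllene oxide, (1R,4R,5R,9S)-trans-oxide | C=C1CC[C@H]2O[C@]2(C)CC[C@@H]2[C@@H]1CC2(C)C
F5 | step 3 | (11R)-C12 alcohol of the trans-oxide | C=C1CC[C@H]2O[C@]2(C)CC[C@@H]2[C@@H]1C[C@@]2(C)CO
F6 | step 3 | TBS ether of F5 | C=C1CC[C@H]2O[C@]2(C)CC[C@@H]2[C@@H]1C[C@@]2(C)CO[Si](C)(C)C(C)(C)C
F7 | step 3 | E-alkene (β-caryophyllene skeleton) with C12 TBS ether | C=C1CC/C=C(C)/CC[C@@H]2[C@@H]1C[C@@]2(C)CO[Si](C)(C)C(C)(C)C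
F8 | step 3 | (4R,5R)-syn-diol with C12 TBS ether | C=C1CC[C@@H](O)[C@](C)(O)CC[C@@H]2[C@@H]1C[C@@]2(C)CO[Si](C)(C)C(C)(C)C
F9 | step 3 | C5 mesylate of F8 | C=C1CC[C@@H](OS(C)(=O)=O)[C@](C)(O)CC[C@@H]2[C@@H]1C[C@@]2(C)CO[Si](C)(C)C(C)(C)C
F10 | step 3 | (4R,5S)-cis-oxide with C12 TBS ether (silyl ether of 5) | C=C1CC[C@@H]2O[C@]2(C)CC[C@@H]2[C@@H]1C[C@@]2(C)CO[Si](C)(C)C(C)(C)C
F11 | step 1 | (−)-isocaryophyllene, (1R,9S,4Z) | C=C1CC/C=C(C)\CC[C@@H]2[C@@H]1CC2(C)C
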